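**Retrosynthetic overview**
1. Target 31 ⇐ protected flavanone 29 (acetal solvolysis, hydrogenolysis) ⇐ hydroxy ketone 28 by Mitsunobu closure of the C2–O1 bond with inversion; the chromanone ring of the flavanone unit is the last ring formed.
2. 28 ⇐ aldehyde 20 + metalated tris-MOM phloroglucinol 22 (1,2-addition, oxidation, unmasking); ring A of the flavanone unit comes from phloroglucinol.
3. 20 ⇐ Evans syn-aldol of arylacetyl oxazolidinone 13 with 4-(benzyloxy)benzaldehyde 14; this joins the two halves at the future C2–C3 bond and sets both stereocentres.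
4. 13 ⇐ flavone-acetic acid 10 ⇐ bromoflavone 7 (palladium-catalysed arylation of a zinc ester enolate).
5. 7 ⇐ Claisen–Schmidt condensation of 4 with 2, then oxidative cyclization; the pyranone ring of the flavone unit is the first ring formed.

Assumption: the SMILES is read as the (2R,3S)-2,3-trans chromanone (the two aryl groups on opposite faces); Ar1 below stands for 2-(benzyloxy)-5-[5,7-bis(benzyloxy)-4-oxo-4H-chromen-2-yl]phenyl.

**Route**

Step 1
Reactants: 1 3-bromo-4-hydroxybenzaldehyde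
Product: 2 4-(benzyloxy)-3-bromobenzaldehyde
Conditions: BnBr, K2CO3, DMF, rt
Reagents that add atoms: benzyl bromide, BrCc1ccccc1
Why: Williamson etherification of the acidic phenol under mild base leaves the aldehyde and the aryl bromide untouched.

Step 2
Reactants: 3 1-(2,4,6-trihydroxyphenyl)ethan-1-one
Product: 4 1-[2,4-bis(benzyloxy)-6-hydroxyphenyl]ethan-1-one
Conditions: BnBr (2.05 equiv), K2CO3, DMF, rt
Reagents that add atoms: benzyl bromide, BrCc1ccccc1
Why: Williamson etherification stops at the dibenzyl ether because the remaining ortho hydroxyl is locked in a hydrogen bond to the acetyl carbonyl.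

Step 3
Reactants: 4 1-[2,4-bis(benzyloxy)-6-hydroxyphenyl]ethan-1-one; 2 4-(benzyloxy)-3-bromobenzaldehyde
Product: 6 (E)-3-[4-(benzyloxy)-3-bromophenyl]-1-[2,4-bis(benzyloxy)-6-hydroxyphenyl]prop-2-en-1-one, via aldol adduct 5 (not isolated)
Conditions: KOH (50% aq), EtOH/THF, rt
Reagents that add atoms: none
Why: Claisen–Schmidt aldol condensation, in which the acetophenone enolate adds to the non-enolizable aldehyde and the aldol 5 dehydrates by E1cB to the conjugated E-chalcone.

Step 4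
Reactants: 6 (E)-chalcone
Product: 7 5,7-bis(benzyloxy)-2-[4-(benzyloxy)-3-bromophenyl]-4H-chromen-4-one
Conditions: I2 (10 mol %), DMSO, 130 °C
Reagents that add atoms: none
Why: Iodine-catalysed oxidative cyclization (oxa-Michael closure then dehydrogenation, DMSO as terminal oxidant) is the standard 2'-hydroxychalcone-to-flavone conversion and tolerates benzyl ethers and the aryl bromide.

Step 5
Reactants: 7 bromoflavone; 8 (2-tert-butoxy-2-oxoethyl)zinc bromide (commercial solution)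
Product: 9 tert-butyl 2-Ar1-acetate
Conditions: Pd2(dba)3 (2 mol %), XPhos (5 mol %), THF, 65 °C
Reagents that add atoms: none
Why: Negishi-type palladium-catalysed alpha-arylation of the Reformatsky reagent (oxidative addition, transmetalation from zinc, reductive elimination) works on ortho-alkoxy aryl bromides, and the soft zinc enolate does not attack the vinylogous-ester carbonyl of the flavone.

Step 6
Reactants: 9 tert-butyl 2-Ar1-acetate
Product: 10 2-Ar1-acetic acid
Conditions: TFA/CH2Cl2 (1:4), 0 °C to rt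
Reagents that add atoms: none
Why: Acidolysis of the tert-butyl ester (E1 loss of isobutene) frees the acid under conditions that leave aryl benzyl ethers intact at room temperature.

Step 7
Reactants: 10 2-Ar1-acetic acid; 11 (S)-4-benzyloxazolidin-2-one
Product: 13 (S)-4-benzyl-3-(2-Ar1-acetyl)oxazolidin-2-one, via mixed pivalic anhydride 12 (not isolated)
Conditions: PivCl, Et3N, THF, –20 °C; then LiCl, 11, rt
Reagents that add atoms: none
Why: N-acylation of the Evans auxiliary through the mixed pivalic anhydride with LiCl/Et3N activation needs no strong base, so the arylacetic acid is not converted into a ketene and the auxiliary stereocentre is untouched.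

Step 8
Reactants: 13 (S)-4-benzyl-3-(2-Ar1-acetyl)oxazolidin-2-one; 14 4-(benzyloxy)benzaldehyde
Product: 17 (S)-4-benzyl-3-[(2S,3S)-2-Ar1-3-[4-(benzyloxy)phenyl]-3-hydroxypropanoyl]oxazolidin-2-one, via dibutylboron Z-enolate 15 (not isolated), via dibutylboron aldolate 16 (not isolated)
Conditions: Bu2BOTf (2.1 equiv), iPr2NEt, CH2Cl2, –78 to 0 °C; 14, –78 to 0 °C; then pH 7 buffer, MeOH, 30% H2O2, 0 °C
Reagents that add atoms: none
Why: Evans syn-aldol reaction, in which soft enolization gives the Z-boron enolate and a closed Zimmerman–Traxler chair with the aldehyde on the face away from the benzyl group of the (S)-auxiliary sets both new centres as (2S,3S), the second equivalent of Bu2BOTf being held by the basic pyranone carbonyl.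

Step 9
Reactants: 17 syn-aldol adduct
Product: 18 (S)-4-benzyl-3-[(2S,3S)-2-Ar1-3-[4-(benzyloxy)phenyl]-3-(triethylsilyloxy)propanoyl]oxazolidin-2-one
Conditions: TESOTf, 2,6-lutidine, CH2Cl2, –78 to 0 °C
Reagents that add atoms: triethylsilyl triflate, CC[Si](CC)(CC)OS(=O)(=O)C(F)(F)F
Why: Silylation of the hindered secondary alcohol with the reactive silyl triflate blocks retro-aldol and protects the carbinol for the next steps without touching a stereocentre.

Step 10
Reactants: 18 TES-protected imide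
Product: 19 (2R,3S)-2-Ar1-3-[4-(benzyloxy)phenyl]-3-(triethylsilyloxy)propan-1-ol
Conditions: LiBH4 (1.5 equiv), H2O (1.5 equiv), Et2O/THF, 0 °C
Reagents that add atoms: none
Why: Reductive cleavage of the activated imide carbonyl by borohydride is much faster than attack on the donor-deactivated vinylogous-ester carbonyl of the flavone and releases the auxiliary (the descriptor at C2 changes only through priorities).

Step 11
Reactants: 19 primary alcohol
Product: 20 (2S,3S)-2-Ar1-3-[4-(benzyloxy)phenyl]-3-(triethylsilyloxy)propanal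
Conditions: Dess–Martin periodinane, NaHCO3, CH2Cl2, 0 °C to rt; used crude
Reagents that add atoms: none
Why: Buffered Dess–Martin oxidation gives the aldehyde without over-oxidation or beta-elimination, and the epimerizable alpha-aryl centre is not critical because C3 of the final chromanone is under thermodynamic control.

Step 12
Reactants: 21 benzene-1,3,5-triol (phloroglucinol)
Product: 22 1,3,5-tris(methoxymethoxy)benzene
Conditions: MOMCl (3.6 equiv), iPr2NEt, CH2Cl2/DMF, 0 °C to rt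
Reagents that add atoms: chloromethyl methyl ether, COCCl
Why: Threefold O-alkylation (Williamson type) with the hard electrophile MOMCl gives the symmetric tris-acetal whose MOM groups later direct lithiation.

Step 13
Reactants: 22 1,3,5-tris(methoxymethoxy)benzene; 20 aldehyde
Product: 25 (1RS,2R,3S)-2-Ar1-3-[4-(benzyloxy)phenyl]-3-(triethylsilyloxy)-1-[2,4,6-tris(methoxymethoxy)phenyl]propan-1-ol, via aryllithium 23 (not isolated), via arylcerium dichloride 24 (not isolated)
Conditions: 22 (1.5 equiv), n-BuLi, THF, 0 °C; CeCl3, –78 °C; then 20, –78 °C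
Reagents that add atoms: none
Why: Directed ortho-lithiation between two MOM ethers, transmetalation to the weakly basic organocerium and 1,2-addition at –78 °C (Imamoto conditions) favour the aldehyde over both enolization and the flavone carbonyl, and the new carbinol centre, formed as a mixture, is erased in the next step.

Step 14
Reactants: 25 carbinol mixture
Product: 26 (2S,3S)-2-Ar1-3-[4-(benzyloxy)phenyl]-3-(triethylsilyloxy)-1-[2,4,6-tris(methoxymethoxy)phenyl]propan-1-one
Conditions: Dess–Martin periodinane, NaHCO3, CH2Cl2, rt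
Reagents that add atoms: none
Why: Dess–Martin oxidation of the benzylic alcohol converges both epimers on one ketone under buffered non-basic conditions that preserve the beta-silyloxy ketone.

Step 15
Reactants: 26 tris-MOM ketone
Product: 27 (2S,3S)-2-Ar1-3-[4-(benzyloxy)phenyl]-1-[2-hydroxy-4,6-bis(methoxymethoxy)phenyl]-3-(triethylsilyloxy)propan-1-one
Conditions: MgBr2·OEt2 (3 equiv), Et2O/CH2Cl2, 0 °C to rt
Reagents that add atoms: none
Why: Chelation-controlled Lewis-acid acetal cleavage, in which magnesium bridged between the ketone oxygen and one ortho MOM ether lets bromide remove only that group and the resulting chelated magnesium phenoxide protects the second ortho and the para MOM ethers.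

Step 16
Reactants: 27 silyl ether
Product: 28 (2S,3S)-2-Ar1-3-[4-(benzyloxy)phenyl]-3-hydroxy-1-[2-hydroxy-4,6-bis(methoxymethoxy)phenyl]propan-1-one
Conditions: HF·pyridine, pyridine, THF, 0 °C to rt
Reagents that add atoms: none
Why: Fluoride-mediated desilylation under buffered, weakly acidic conditions frees the benzylic alcohol without retro-aldol, elimination or ionization.

Step 17
Reactants: 28 hydroxy ketone
Product: 29 (2R,3S)-3-Ar1-2-[4-(benzyloxy)phenyl]-5,7-bis(methoxymethoxy)chroman-4-one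
Conditions: PPh3, DIAD, THF (0.01 M), 0 °C to rt
Reagents that add atoms: none
Why: Intramolecular Mitsunobu etherification, in which the hydrogen-bonded phenol displaces the benzylic oxyphosphonium in a six-membered SN2 closure with inversion, turns the (3S)-carbinol into (2R) next to the untouched (S)-centre and gives the trans-diequatorial 2,3-diaryl chromanone.

Step 18
Reactants: 29 protected flavanone
Product: 30 (2R,3S)-3-Ar1-2-[4-(benzyloxy)phenyl]-5,7-dihydroxychroman-4-one
Conditions: 3 M aq HCl, MeOH/THF, 45 °C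
Reagents that add atoms: none
Why: Acid-catalysed acetal solvolysis removes both MOM ethers under conditions that spare benzyl ethers and do not open the chromanone ring, with C3 staying in its favoured trans arrangement.

Step 19
Reactants: 30 tetrabenzyl ether
Product: 31 (2R,3S)-3-[5-(5,7-dihydroxy-4-oxo-4H-chromen-2-yl)-2-hydroxyphenyl]-5,7-dihydroxy-2-(4-hydroxyphenyl)chroman-4-one
Conditions: H2 (1 atm), 10% Pd/C, EtOAc/MeOH, rt
Reagents that add atoms: none
Why: Neutral hydrogenolysis of the four benzyl ethers over Pd/C is faster than reduction of the flavone double bond or either carbonyl and leaves both stereocentres untouched, giving the (2R,3S)-trans target.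

**Compound list**
1 | 3-bromo-4-hydroxybenzaldehyde | O=Cc1ccc(O)c(Br)c1 | starting material
2 | 4-(benzyloxy)-3-bromobenzaldehyde | O=Cc1ccc(OCc2ccccc2)c(Br)c1 | intermediate
3 | 1-(2,4,6-trihydroxyphenyl)ethan-1-one | CC(=O)c1c(O)cc(O)cc1O | starting material
4 | 1-[2,4-bis(benzyloxy)-6-hydroxyphenyl]ethan-1-one | CC(=O)c1c(O)cc(OCc2ccccc2)cc1OCc1ccccc1 | intermediate
5 | racemic 3-[4-(benzyloxy)-3-bromophenyl]-1-[2,4-bis(benzyloxy)-6-hydroxyphenyl]-3-hydroxypropan-1-one (aldol adduct) | O=C(CC(O)c1ccc(OCc2ccccc2)c(Br)c1)c1c(O)cc(OCc2ccccc2)cc1OCc1ccccc1 | intermediate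
6 | (E)-3-[4-(benzyloxy)-3-bromophenyl]-1-[2,4-bis(benzyloxy)-6-hydroxyphenyl]prop-2-en-1-one | O=C(/C=C/c1ccc(OCc2ccccc2)c(Br)c1)c1c(O)cc(OCc2ccccc2)cc1OCc1ccccc1 | intermediate
7 | 5,7-bis(benzyloxy)-2-[4-(benzyloxy)-3-bromophenyl]-4H-chromen-4-one | O=c1cc(-c2ccc(OCc3ccccc3)c(Br)c2)oc2cc(OCc3ccccc3)cc(OCc3ccccc3)c12 | intermediate
8 | (2-tert-butoxy-2-oxoethyl)zinc bromide | CC(C)(C)OC(=O)C[Zn]Br | starting material
9 | tert-butyl 2-{2-(benzyloxy)-5-[5,7-bis(benzyloxy)-4-oxo-4H-chromen-2-yl]phenyl}acetate | CC(C)(C)OC(=O)Cc1cc(-c2cc(=O)c3c(OCc4ccccc4)cc(OCc4ccccc4)cc3o2)ccc1OCc1ccccc1 | intermediate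
10 | 2-{2-(benzyloxy)-5-[5,7-bis(benzyloxy)-4-oxo-4H-chromen-2-yl]phenyl}acetic acid | OC(=O)Cc1cc(-c2cc(=O)c3c(OCc4ccccc4)cc(OCc4ccccc4)cc3o2)ccc1OCc1ccccc1 | intermediate
11 | (S)-4-benzyloxazolidin-2-one | O=C1N[C@@H](Cc2ccccc2)CO1 | starting material
12 | 2-Ar1-acetic pivalic anhydride | CC(C)(C)C(=O)OC(=O)Cc1cc(-c2cc(=O)c3c(OCc4ccccc4)cc(OCc4ccccc4)cc3o2)ccc1OCc1ccccc1 | intermediate
13 | (S)-4-benzyl-3-(2-Ar1-acetyl)oxazolidin-2-one | O=C(Cc1cc(-c2cc(=O)c3c(OCc4ccccc4)cc(OCc4ccccc4)cc3o2)ccc1OCc1ccccc1)N1C(=O)OC[C@@H]1Cc1ccccc1 | intermediate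
14 | 4-(benzyloxy)benzaldehyde | O=Cc1ccc(OCc2ccccc2)cc1 | starting material
15 | dibutylboron (Z)-enolate of 13 | CCCCB(CCCC)O/C(=C\c1cc(-c2cc(=O)c3c(OCc4ccccc4)cc(OCc4ccccc4)cc3o2)ccc1OCc1ccccc1)N1C(=O)OC[C@@H]1Cc1ccccc1 | intermediate
16 | O-dibutylboryl aldolate of 17 | O=C([C@@H](c1cc(-c2cc(=O)c3c(OCc4ccccc4)cc(OCc4ccccc4)cc3o2)ccc1OCc1ccccc1)[C@H](OB(CCCC)CCCC)c1ccc(OCc2ccccc2)cc1)N1C(=O)OC[C@@H]1Cc1ccccc1 | intermediate
17 | (S)-4-benzyl-3-[(2S,3S)-2-Ar1-3-[4-(benzyloxy)phenyl]-3-hydroxypropanoyl]oxazolidin-2-one | O=C([C@@H](c1cc(-c2cc(=O)c3c(OCc4ccccc4)cc(OCc4ccccc4)cc3o2)ccc1OCc1ccccc1)[C@H](O)c1ccc(OCc2ccccc2)cc1)N1C(=O)OC[C@@H]1Cc1ccccc1 | intermediate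
18 | (S)-4-benzyl-3-[(2S,3S)-2-Ar1-3-[4-(benzyloxy)phenyl]-3-(triethylsilyloxy)propanoyl]oxazolidin-2-one | O=C([C@@H](c1cc(-c2cc(=O)c3c(OCc4ccccc4)cc(OCc4ccccc4)cc3o2)ccc1OCc1ccccc1)[C@H](O[Si](CC)(CC)CC)c1ccc(OCc2ccccc2)cc1)N1C(=O)OC[C@@H]1Cc1ccccc1 | intermediate
19 | (2R,3S)-2-Ar1-3-[4-(benzyloxy)phenyl]-3-(triethylsilyloxy)propan-1-ol | OC[C@@H](c1cc(-c2cc(=O)c3c(OCc4ccccc4)cc(OCc4ccccc4)cc3o2)ccc1OCc1ccccc1)[C@H](O[Si](CC)(CC)CC)c1ccc(OCc2ccccc2)cc1 | intermediate
20 | (2S,3S)-2-Ar1-3-[4-(benzyloxy)phenyl]-3-(triethylsilyloxy)propanal | O=C[C@@H](c1cc(-c2cc(=O)c3c(OCc4ccccc4)cc(OCc4ccccc4)cc3o2)ccc1OCc1ccccc1)[C@H](O[Si](CC)(CC)CC)c1ccc(OCc2ccccc2)cc1 | intermediate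
21 | benzene-1,3,5-triol (phloroglucinol) | Oc1cc(O)cc(O)c1 | starting material
22 | 1,3,5-tris(methoxymethoxy)benzene | COCOc1cc(OCOC)cc(OCOC)c1 | intermediate
23 | [2,4,6-tris(methoxymethoxy)phenyl]lithium | [Li]c1c(OCOC)cc(OCOC)cc1OCOC | intermediate
24 | dichloro[2,4,6-tris(methoxymethoxy)phenyl]cerium | Cl[Ce](Cl)c1c(OCOC)cc(OCOC)cc1OCOC | intermediate
25 | (1RS,2R,3S)-2-Ar1-3-[4-(benzyloxy)phenyl]-3-(triethylsilyloxy)-1-[2,4,6-tris(methoxymethoxy)phenyl]propan-1-ol (C1 epimer mixture) | OC(c1c(OCOC)cc(OCOC)cc1OCOC)[C@@H](c1cc(-c2cc(=O)c3c(OCc4ccccc4)cc(OCc4ccccc4)cc3o2)ccc1OCc1ccccc1)[C@H](O[Si](CC)(CC)CC)c1ccc(OCc2ccccc2)cc1 | intermediate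
26 | (2S,3S)-2-Ar1-3-[4-(benzyloxy)phenyl]-3-(triethylsilyloxy)-1-[2,4,6-tris(methoxymethoxy)phenyl]propan-1-one | O=C(c1c(OCOC)cc(OCOC)cc1OCOC)[C@@H](c1cc(-c2cc(=O)c3c(OCc4ccccc4)cc(OCc4ccccc4)cc3o2)ccc1OCc1ccccc1)[C@H](O[Si](CC)(CC)CC)c1ccc(OCc2ccccc2)cc1 | intermediate
27 | (2S,3S)-2-Ar1-3-[4-(benzyloxy)phenyl]-1-[2-hydroxy-4,6-bis(methoxymethoxy)phenyl]-3-(triethylsilyloxy)propan-1-one | O=C(c1c(O)cc(OCOC)cc1OCOC)[C@@H](c1cc(-c2cc(=O)c3c(OCc4ccccc4)cc(OCc4ccccc4)cc3o2)ccc1OCc1ccccc1)[C@H](O[Si](CC)(CC)CC)c1ccc(OCc2ccccc2)cc1 | intermediate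
28 | (2S,3S)-2-Ar1-3-[4-(benzyloxy)phenyl]-3-hydroxy-1-[2-hydroxy-4,6-bis(methoxymethoxy)phenyl]propan-1-one | O=C(c1c(O)cc(OCOC)cc1OCOC)[C@@H](c1cc(-c2cc(=O)c3c(OCc4ccccc4)cc(OCc4ccccc4)cc3o2)ccc1OCc1ccccc1)[C@H](O)c1ccc(OCc2ccccc2)cc1 | intermediate
29 | (2R,3S)-3-Ar1-2-[4-(benzyloxy)phenyl]-5,7-bis(methoxymethoxy)chroman-4-one | O=C1c2c(OCOC)cc(OCOC)cc2O[C@@H](c2ccc(OCc3ccccc3)cc2)[C@@H]1c1cc(-c2cc(=O)c3c(OCc4ccccc4)cc(OCc4ccccc4)cc3o2)ccc1OCc1ccccc1 | intermediate
30 | (2R,3S)-3-Ar1-2-[4-(benzyloxy)phenyl]-5,7-dihydroxychroman-4-one | O=C1c2c(O)cc(O)cc2O[C@@H](c2ccc(OCc3ccccc3)cc2)[C@@H]1c1cc(-c2cc(=O)c3c(OCc4ccccc4)cc(OCc4ccccc4)cc3o2)ccc1OCc1ccccc1 | intermediate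
31 | (2R,3S)-3-[5-(5,7-dihydroxy-4-oxo-4H-chromen-2-yl)-2-hydroxyphenyl]-5,7-dihydroxy-2-(4-hydroxyphenyl)chroman-4-one | O=C1c2c(O)cc(O)cc2O[C@@H](c2ccc(O)cc2)[C@@H]1c1cc(-c2cc(=O)c3c(O)cc(O)cc3o2)ccc1O | target

**Step count**
Total steps: 19. Longest linear sequence: 17 steps (1 → 2 → 6 → 7 → 9 → 10 → 13 → 17 → 18 → 19 → 20 → 25 → 26 → 27 → 28 → 29 → 30 → 31). Steps 2 and 12 are one-step side branches.

**Steps most likely to fail**

Step 17 (Mitsunobu ring closure). The activated benzylic alcohol sits beta to a ketone with an acidic alpha-aryl proton, so elimination to the chalcone can compete with the SN2 closure, and the para-benzyloxy group makes ionization possible. Fallback: set out from 28 and let the elimination happen on purpose. The same PPh3/DIAD treatment without high dilution, or a separate dehydration, gives the alpha-aryl-2'-hydroxychalcone F1. The ring is then closed by a catalyst-controlled asymmetric intramolecular oxa-Michael addition with a quinine- or quinidine-derived bifunctional thiourea (10 mol %, toluene, 0 °C), the pseudoenantiomer being chosen by screening. C3 then settles trans by enolization and the ee is upgraded by crystallization. The fallback comes back to the route at 29.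

Step 13 (organocerium addition to aldehyde 20). The aldehyde is hindered and enolizable, the nucleophile has two ortho substituents, and the flavone carbonyl is a competing electrophile. Fallback: set out from 18 and make the ketone by acyl cross-coupling instead of addition and oxidation. LiSEt (EtSH, n-BuLi, THF, 0 °C) displaces the auxiliary and gives the S-ethyl thioester F2. Fukuyama coupling of F2 with the arylzinc chloride F3 (from 22 by n-BuLi then ZnCl2) under PdCl2(PPh3)2 catalysis in THF/toluene at rt gives the ketone directly. This comes back to the route at 26 and also bypasses the borohydride step.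

Step 5 (palladium-catalysed arylation of zinc reagent 8). The aryl bromide is ortho-alkoxy-substituted and electron-rich, the flavone is poorly soluble, and the quality of the zinc enolate is critical. Fallback: set out from 7 and install the two-carbon acid by allylation and oxidative cleavage. Stille coupling with allyltributylstannane (Pd(PPh3)4, toluene, 100 °C) gives the 3'-allylflavone F4. Lemieux–Johnson cleavage (OsO4 cat., NaIO4, 2,6-lutidine, dioxane/H2O) gives the arylacetaldehyde F5. Pinnick oxidation (NaClO2, NaH2PO4, 2-methyl-2-butene, t-BuOH/H2O) then comes back to the route at 10.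

**Further compounds**
F1 | step 17 | 2-Ar1-3-[4-(benzyloxy)phenyl]-1-[2-hydroxy-4,6-bis(methoxymethoxy)phenyl]prop-2-en-1-one (E/Z mixture) | O=C(c1c(O)cc(OCOC)cc1OCOC)C(=Cc1ccc(OCc2ccccc2)cc1)c1cc(-c2cc(=O)c3c(OCc4ccccc4)cc(OCc4ccccc4)cc3o2)ccc1OCc1ccccc1
F2 | step 13 | S-ethyl (2S,3S)-2-Ar1-3-[4-(benzyloxy)phenyl]-3-(triethylsilyloxy)propanethioate | CCSC(=O)[C@@H](c1cc(-c2cc(=O)c3c(OCc4ccccc4)cc(OCc4ccccc4)cc3o2)ccc1OCc1ccccc1)[C@H](O[Si](CC)(CC)CC)c1ccc(OCc2ccccc2)cc1
F3 | step 13 | chloro[2,4,6-tris(methoxymethoxy)phenyl]zinc | Cl[Zn]c1c(OCOC)cc(OCOC)cc1OCOC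
F4 | step 5 | 2-[3-allyl-4-(benzyloxy)phenyl]-5,7-bis(benzyloxy)-4H-chromen-4-one | C=CCc1cc(-c2cc(=O)c3c(OCc4ccccc4)cc(OCc4ccccc4)cc3o2)ccc1OCc1ccccc1
F5 | step 5 | 2-{2-(benzyloxy)-5-[5,7-bis(benzyloxy)-4-oxo-4H-chromen-2-yl]phenyl}acetaldehyde | O=CCc1cc(-c2cc(=O)c3c(OCc4ccccc4)cc(OCc4ccccc4)cc3o2)ccc1OCc1ccccc1
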